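**Retrosynthetic overview**
1. Locants: C1 = oxirane carbon bearing CH2OBz (C7), C2 = CHOH, C3 = CHOBz, C4=C5, C6 = oxirane CH. Enabling feature: in the six-membered ring the C4=C5 double bond lies opposite the C1–C2 bond, and both allylic carbons C3 and C6 carry oxygen. C3–C4=C5–C6 plus one oxygen is therefore a furan, and C7–C1–C2 (oxygen on C7 and C2) is a malondialdehyde.
2. The oxirane comes last: the free C2–OH of dienol 11 delivers oxygen to C1=C6. Both benzoates are placed before that, C3 first under transient boronate masking of C7–OH/C2–OH, then C7.
3. The C1=C6/C4=C5 diene arises from bromo-oxanorbornene 6 by reductive β-elimination of C1–Br against the C6–O bridge bond. The former furan oxygen stays on C3.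
4. The bicycle arises from furan and the (Z)-enol benzoate of 2-bromomalonaldehyde in one enantioselective, dearomative [4+2] cycloaddition. This makes C2–C3 and C1–C6 and assembles all seven skeletal carbons.
5. Ring order: carbocycle together with a temporary oxa-bridge (step 2), bridge opened (step 4), oxirane (step 7).

Key step: step 2

Assumption: the sense of induction is extrapolated from the behaviour of this catalyst family with 2-bromoacrolein, which points to the (R)-tryptophan-derived catalyst for 5; should the adduct prove antipodal, the (S)-tryptophan-derived catalyst is used and nothing else changes.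

Step 1
Reactants: 1 2-bromomalonaldehyde; 2 benzoyl chloride
Product: 3 (Z)-2-bromo-3-oxoprop-1-en-1-yl benzoate (OBz trans to CHO, cis to Br)
Conditions: Et3N (1.1 equiv), CH2Cl2, 0 °C
Reagents that add atoms: benzoyl chloride, O=C(Cl)c1ccccc1
Why: O-acylation of the W-shaped enolate of the 1,3-dialdehyde (enol ester formation) should give the vinylogous anhydride with the benzoyloxy group trans to the remaining formyl group and cis to bromine, the geometry that later places the C2 oxygen endo.

Step 2
Reactants: 3 (Z)-2-bromo-3-oxoprop-1-en-1-yl benzoate; 4 furan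
Product: 5 (1R,2S,3R,4S)-3-bromo-3-formyl-7-oxabicyclo[2.2.1]hept-5-en-2-yl benzoate (Br and OBz endo, CHO exo)
Conditions: 4 (10 equiv), (4R)-2-butyl-4-(1H-indol-3-ylmethyl)-3-tosyl-1,3,2-oxazaborolidin-5-one (20 mol %, made in situ from N-tosyl-(R)-tryptophan and BuB(OH)2), CH2Cl2, −78 °C; cold quench, crude kept below 0 °C
Reagents that add atoms: none
Why: The boron atom of the catalyst binds the formyl oxygen of 3, and furan then adds through its two α-carbons to the activated C1=C2 bond in a concerted, asynchronous, suprafacial [4π+2π] cycloaddition (enantioselective Diels–Alder reaction) that forms C2–C3 and C1–C6 together and gives up the furan aromaticity. The closest known reaction type is the oxazaborolidinone-catalysed cycloaddition of furan to 2-bromoacrolein, from which 3 differs only by a β-acyloxy group that is a weak donor and leaves the enal electron-poor. Both new rings, the cyclohexene C1–C6 and the saturated oxolane O–C3–C2–C1–C6, are closed in the cycloaddition mode, while the old furan ring survives as the 2,5-dihydrofuran half of the 7-oxabicyclo[2.2.1]heptene. The cis relation of Br on C1 and OBz on C2 is copied from the Z geometry of 3, their endo position (anti to the oxygen bridge, formyl exo) follows from the formyl-exo preference of α-bromo enals, C3 and C6 are fixed by suprafacial addition to the flat diene, and the absolute sense is set by the indole ring of the catalyst, which covers one face of the bound s-cis enal. The step needs formyl-exo selectivity, face selectivity and cycloaddition in preference to vinylogous Friedel–Crafts substitution at C2, which are secured by the α-bromine, the catalyst pocket and the low temperature with excess furan, and the twofold symmetry of furan removes any regiochemical question. Because furan adducts revert on warming, 5 is kept cold and reduced at once.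

Step 3
Reactants: 5 bromo aldehyde benzoate
Product: 6 (1R,2S,3S,4S)-3-bromo-3-(hydroxymethyl)-7-oxabicyclo[2.2.1]hept-5-en-2-ol (Br and OH endo, CH2OH exo)
Conditions: DIBAL-H (4.5 equiv), CH2Cl2, −78 to 0 °C; aq. Rochelle salt
Reagents that add atoms: none
Why: Hydride 1,2-reduction of the aldehyde and reductive cleavage of the activating benzoate (ester reduction) run without base, so the tertiary bromide, the bromohydrin array and the alkene survive, no stereocentre is touched, and loss of the carbonyl group shuts down cycloreversion.

Step 4
Reactants: 6 bromo diol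
Product: 7 (1R,2R)-3-(hydroxymethyl)cyclohexa-3,5-diene-1,2-diol (trans-diol)
Conditions: activated Zn dust (10 equiv), THF/H2O 9:1, sonication, 25–35 °C
Reagents that add atoms: none
Why: In this Boord-type reductive β-elimination (as in the Bernet–Vasella fragmentation) zinc reduces the tertiary C1–Br bond, which the bicycle holds antiperiplanar to the strained, allylic C6–O bridge bond, so the bridge oxygen should leave in preference to the two hydroxyl groups, giving the C1=C6/C4=C5 diene and leaving the former furan oxygen as C3–OH trans to C2–OH with C2 and C3 untouched.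

Step 5
Reactants: 7 triol; 2 benzoyl chloride
Product: 10 (1R,6R)-6-hydroxy-5-(hydroxymethyl)cyclohexa-2,4-dien-1-yl benzoate, via cyclic phenylboronate 8 (not isolated), via O-benzoyl phenylboronate 9 (not isolated)
Conditions: PhB(OH)2 (1.05 equiv), pyridine, 4 Å MS, rt; 2 (1.2 equiv), 0 °C; pinacol (2 equiv), rt
Reagents that add atoms: benzoyl chloride, O=C(Cl)c1ccccc1; phenylboronic acid, OB(O)c1ccccc1 (its atoms stay only in 8 and 9)
Why: In this transient boronic ester protection the 1,3-related C7 and C2 hydroxyls close a six-membered phenylboronate (the trans-1,2-diol would need a strained five-membered ring), only C3–OH is left for acylation, and transesterification with pinacol frees the diol under neutral conditions without touching a stereocentre.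

Step 6
Reactants: 10 C3 benzoate diol; 2 benzoyl chloride
Product: 11 [(5R,6R)-5-(benzoyloxy)-6-hydroxycyclohexa-1,3-dien-1-yl]methyl benzoate
Conditions: 2 (1.05 equiv), 2,4,6-collidine, CH2Cl2, −40 °C
Reagents that add atoms: benzoyl chloride, O=C(Cl)c1ccccc1
Why: Kinetically selective acylation of a primary alcohol with acid chloride and collidine at low temperature should take the allylic C7–OH, because the secondary C2–OH is flanked by the substituted C1 and the C3 benzoate.

Step 7
Reactants: 11 dienol dibenzoate
Product: 12 [(1S,2S,3R,6R)-3-(benzoyloxy)-2-hydroxy-7-oxabicyclo[4.1.0]hept-4-en-1-yl]methyl benzoate (target)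
Conditions: VO(acac)2 (5 mol %), t-BuOOH (1.3 equiv, decane), CH2Cl2, 0 °C
Reagents that add atoms: tert-butyl hydroperoxide, CC(C)(C)OO
Why: In this hydroxyl-directed, vanadium-catalysed epoxidation the C2 alkoxide binds the metal and delivers oxygen to the adjacent, more electron-rich trisubstituted C1=C6 bond from its own face, which sets C1 and C6 cis to C2–OH and anti to the C3 benzoate, while the merely homoallylic disubstituted C4=C5 bond stays.

**Compound list**
1 | 2-bromomalonaldehyde | O=CC(Br)C=O | starting material
2 | benzoyl chloride | O=C(Cl)c1ccccc1 | starting material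
3 | (Z)-2-bromo-3-oxoprop-1-en-1-yl benzoate | O=C/C(Br)=C/OC(=O)c1ccccc1 | intermediate
4 | furan | c1ccoc1 | starting material
5 | (1R,2S,3R,4S)-3-bromo-3-formyl-7-oxabicyclo[2.2.1]hept-5-en-2-yl benzoate | O=C[C@]1(Br)[C@@H](OC(=O)c2ccccc2)[C@H]2C=C[C@@H]1O2 | intermediate
6 | (1R,2S,3S,4S)-3-bromo-3-(hydroxymethyl)-7-oxabicyclo[2.2.1]hept-5-en-2-ol | OC[C@]1(Br)[C@@H](O)[C@H]2C=C[C@@H]1O2 | intermediate
7 | (1R,2R)-3-(hydroxymethyl)cyclohexa-3,5-diene-1,2-diol | OCC1=CC=C[C@@H](O)[C@@H]1O | intermediate
8 | (8R,8aR)-2-phenyl-8,8a-dihydro-4H-benzo[d][1,3,2]dioxaborinin-8-ol | O[C@@H]1C=CC=C2COB(c3ccccc3)O[C@@H]12 | intermediate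
9 | (8R,8aR)-2-phenyl-8,8a-dihydro-4H-benzo[d][1,3,2]dioxaborinin-8-yl benzoate | O=C(c1ccccc1)O[C@@H]1C=CC=C2COB(c3ccccc3)O[C@@H]12 | intermediate
10 | (1R,6R)-6-hydroxy-5-(hydroxymethyl)cyclohexa-2,4-dien-1-yl benzoate | OCC1=CC=C[C@@H](OC(=O)c2ccccc2)[C@@H]1O | intermediate
11 | [(5R,6R)-5-(benzoyloxy)-6-hydroxycyclohexa-1,3-dien-1-yl]methyl benzoate | O=C(OCC1=CC=C[C@@H](OC(=O)c2ccccc2)[C@@H]1O)c1ccccc1 | intermediate
12 | [(1S,2S,3R,6R)-3-(benzoyloxy)-2-hydroxy-7-oxabicyclo[4.1.0]hept-4-en-1-yl]methyl benzoate | O=C(OC[C@@]12O[C@@H]1C=C[C@@H](OC(=O)c1ccccc1)[C@@H]2O)c1ccccc1 | target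

Total step count: 7. Longest linear sequence: 7 steps (from 1).

**Steps most likely to fail**

Step 2. The trisubstituted dienophile may turn over slowly. Furan may attack C2 in a vinylogous Friedel–Crafts substitution with loss of benzoate. The adduct may revert during handling, or face selectivity may be incomplete. The fallback replaces catalyst control by auxiliary control; it sets out from 1 and comes back at 6.
- 1 is O-acylated with (1S)-camphanic chloride (Et3N, CH2Cl2, 0 °C) to the (Z)-enol camphanate F1.
- F1 is combined with neat furan 4 under mild ZnI2 promotion or high pressure, without a strong Lewis acid.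
- The formyl-exo diastereomers are separated by fractional crystallisation to give the camphanate adduct F2, which has the configuration of 5.
- Excess DIBAL-H, as in step 3, removes the auxiliary and reduces the aldehyde in one stroke to give 6.

Step 4. The C7 hydroxyl may leave instead of the bridge oxygen. The organozinc may simply be protonated (plain debromination). The water-soluble triol may dehydrate and aromatise under zinc-salt Lewis acidity. The fallback moves the fragmentation to an aprotic, protected setting and uses the order of events, not a boronate, to mark C3–O; it sets out from 6 and comes back at 10.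
- 6 is silylated (TESCl, imidazole, DMF, 0 °C) to the bis(triethylsilyl) ether of 6 F3.
- Reductive lithiation with lithium 4,4'-di-tert-butylbiphenylide (THF, −78 °C) generates the C1 carbanion, which should expel the aligned, strained bridge oxygen.
- The released C3 lithium alkoxide is quenched in the same flask with 2 to give the bis(triethylsilyl) ether of 10 F4.
- Mild solvolysis (AcOH/THF/H2O, 0 °C) gives 10, which also bypasses 7 and step 5.

Step 7. The dienol may be oxidised to the dienone and then aromatise. The vinyl oxirane may be opened by the Lewis-acidic metal. Oxygen may go to C4=C5, or facial selectivity may be poor. The fallback uses reagent control on the primary allylic alcohol one step earlier; it sets out from 10 and comes back at 12.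
- 10 undergoes Katsuki–Sharpless epoxidation (Ti(OiPr)4, D-(−)-diethyl tartrate, t-BuOOH, 4 Å MS, CH2Cl2, −20 °C).
- By the empirical rule that the L-(+)-tartrate gives the (2S) series, the D-(−)-tartrate should deliver oxygen to the face syn to C2–OH, so reagent and substrate control are expected to reinforce each other.
- This gives the epoxy diol F5.
- Selective benzoylation of the primary hydroxyl of F5 (2, collidine, CH2Cl2, −40 °C) gives 12.

**Further compounds**
F1 | step 2 | (Z)-2-bromo-3-oxoprop-1-en-1-yl (1S,4R)-camphanate | CC1(C)[C@@]2(C)CC[C@]1(C(=O)O/C=C(Br)/C=O)OC2=O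
F2 | step 2 | (1R,2S,3R,4S)-3-bromo-3-formyl-7-oxabicyclo[2.2.1]hept-5-en-2-yl (1S,4R)-camphanate | CC1(C)[C@@]2(C)CC[C@]1(C(=O)O[C@H]3[C@H]4C=C[C@H](O4)[C@]3(Br)C=O)OC2=O
F3 | step 4 | bis(triethylsilyl) ether of 6 | CC[Si](CC)(CC)OC[C@]1(Br)[C@@H](O[Si](CC)(CC)CC)[C@H]2C=C[C@@H]1O2
F4 | step 4 | bis(triethylsilyl) ether of 10 | CC[Si](CC)(CC)OCC1=CC=C[C@@H](OC(=O)c2ccccc2)[C@@H]1O[Si](CC)(CC)CC
F5 | step 7 | (1S,2S,3R,6R)-2-hydroxy-1-(hydroxymethyl)-7-oxabicyclo[4.1.0]hept-4-en-3-yl benzoate | OC[C@@]12O[C@@H]1C=C[C@@H](OC(=O)c1ccccc1)[C@@H]2O
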